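The runs come from a simulation on assumed constants; the scatter is artificial.

The eta run, richer in L than alpha, holds D 24.2%, Z 38.7% and E 27.3% at its last reading, at 3.00 h.

| setting | alpha | eta | green | blue |
|---|---|---|---|---|
| D | 0.10 M | 0.10 M | 0.10 M | 0.10 M |
| Z | 0.10 M | 0.10 M | 0.10 M | 0.10 M |
| L | 0.37 M | 0.46 M | 0.250 M | 0.380 M |
| remark | run made earlier | run made earlier |  |  |
| time |  |  | 4.0 h | 4.0 h |

| run | time / h | E / % | D / % | Q / % | Z / % |
|---|---|---|---|---|---|
| alpha | 0.667 | 10.7 | 39.2 | 4.4 | 46.6 |
| alpha | 1.33 | 15.2 | 34.9 | 4.5 | 43.9 |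
| alpha | 2.00 | 19.5 | 31.0 | 7.2 | 42.0 |
| alpha | 3.00 | 26.3 | 26.4 | 10.2 | 41.5 |
| eta | 0.250 | 3.6 | 43.2 | 2.2 | 50.3 |
| eta | 0.500 | 8.6 | 40.3 | 3.4 | 45.4 |
| eta | 1.33 | 18.9 | 30.8 | 7.3 | 42.5 |
| eta | 3.00 | 27.3 | 24.2 | 11.2 | 38.7 |

(scatter of a reading: 1 percentage point)

* which of these there is most of at the end, counted by the substrate in it, green (E / Z / Q / D)
* which of these there is most of at the end, counted by the substrate in it, blue (E / Z / Q / D)
* final amount of the leader among these, as a percentage of the D and Z together charged, in green
* final amount of the leader among these, as a percentage of the D and Z together charged, in blue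

- L is single-handed; D and Z are mirror images of each other, charged as a racemate, each of them at the stated concentration
- the handed part of L does not stay in what it makes, so the products of the two hands are mirror images too

So D and E together stand near the 50% of the total that D brought, and E is about that figure less D. It follows that E passes Z once the remaining sum T, which is D plus Z, falls below 50%, and Z is the larger substrate at that reading. But T in eta is still 62.9%, down from 73.3% at 1.33 h. Drawing that fall in eta straight on to 4.0 h gives 56.7%, the straight-line sum T, which stands above 50% by 6.7 percentage points, against a scatter of 1 point on a reading. Blue and green are each charged with less L than eta, so this reckoning expects Z to lead in both. It names the leader, not its amount.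

The forecast gives Z in both, 42% in green and 39.5% in blue: “unreacted Z leads in both”.

Z leads green with 41.0% and blue with 38.2%.

    L + D → E (k = 0.0170 M⁻¹ min⁻¹)
    L + Z → Q (k = 0.00550 M⁻¹ min⁻¹)
    D ⇌ Z (k = 2.30 × 10⁻⁴ min⁻¹)
    2 L → G (k = 0.00950 M⁻¹ min⁻¹)

Blue ends at T = 61.3%, above the straight-line 56.7%, and green ends at 69.3%. A neighbouring flask is green charged with 1.0 M of L and read at 4.00 h. Its D of 12.7% and Z of 30.8% sum to 43.5%, below 50%, so the test puts E ahead of Z, and E stands there at 38.2%.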